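## Structural features

Pseudopentafuhalol D is a linear chain of five benzene rings, lettered A to E from the 2,4,6-trihydroxyphenyl end. The rings are joined only by four diaryl ether oxygens and carry thirteen free phenolic hydroxyls. There is no stereocentre and no ring–ring carbon bond, so the whole problem is one of oxygen placement and ether formation. Ring A is a phloroglucinol bound through its C1 oxygen. Ring B has four oxygens and ring C has four (a 3,4,5-trioxygenated ring with a further oxygen at C1). Ring D has five oxygens and one CH, and ring E is 3,4,5-trihydroxyphenyl. The free pyrogallol and hydroxyquinol units oxidise easily in air and base, so every hydroxyl should travel as an ether until the last step; the diaryl ethers themselves are robust. The real difficulty is steric: the A–O–B ether has three ortho oxygen substituents (two on ring A, one on ring B), and the B–O–C and D–O–E ethers each have two on the phenol side. The key step uses ring B: its C6 oxygen (ether to ring C) is para to the C3 hydroxyl and is flanked by the hydroxylated C5 and by C1, which bears the ring A oxygen, while C2 and C4 are CH. This pattern maps onto a 3-alkoxycyclobutenedione (C3, C4, C5, C6) plus a 1-aryloxyvinyl unit (C1, C2).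

## Logic of the disconnections

**32 to 31.** The thirteen O–methyl bonds are cut last. Methyl ethers are the only masks that survive organolithiums, heating and copper catalysis, and they keep the polyphenol protected from air. The forward step must be one exhaustive dealkylation that spares the four diaryl ethers, with an oxygen-free work-up.

**31 to 21 and 30.** The bond between the ring B ether oxygen and ring C carbon 1 is cut, with the oxygen left on ring B. Ring B is the crowded partner (two ortho substituents), whereas the ring C carbon has two ortho hydrogens, so ring C is the better electrophile. The cut divides the target into a two-ring and a three-ring half. The forward step is a copper-catalysed etherification that must accept a doubly ortho-substituted phenol.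

**21 to 20 to 19.** Two protecting-group moves exchange the roles of the para oxygens of ring B: benzyl is removed from the C6 oxygen and methyl is placed on the C3 oxygen. This is needed because the ring construction gives a free C3 hydroxyl and a masked C6 oxygen, the opposite of what the coupling requires. The demand is only that benzyl and methyl are orthogonal.

**19 to 16 (strategic cut).** Ring B is opened at the C2–C3 bond and refolded into a four-membered ring by joining C3 to C6. An aromatic ring with four differentiated oxygens becomes a cyclobutenone carrying a vinyl ether, and the A–O–B ether is no longer an aryl–oxygen bond on the ring B side. The forward ring opening must turn the benzyloxy group outward so that the vinyl group can reach the ketene.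

**16 to 15 to 13 and 3.** The O–benzyl bond is cut, then the C–C bond between the carbinol carbon (future C6) and the oxygen-bearing vinyl carbon (future C1). This gives the four-carbon dione 3 and a two-carbon enol ether unit. The carbanion 14 made from 13 must add only to the carbonyl next to the methoxy-bearing carbon.

**3 to 1.** One methoxy of 1 is exchanged for hydrogen, because ring B needs only one oxygen (C5) and one CH (C4) from this side. The forward reduction must stop after one hydride.

**13 to 12 to 9 to 6 and 7.** The elements of HBr are removed, then the bond between the ring A oxygen and the future ring B carbon 1 is cut between phenol 6 and the two-carbon unit 7. This is the bond that would otherwise be the triply ortho-flanked diaryl ether; here it is made at a non-aromatic carbon. The forward sequence needs Markovnikov hydrobromination and careful handling of a sensitive ynol ether.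

**6 to 4.** The phenol oxygen is traced to a formyl group (Dakin retron). 4 is stable and cheap, and the air-sensitive 6 is made fresh.

**30 to 26 and 29.** The bond between the ring D ether oxygen and ring C carbon 5 is cut, with the oxygen left on ring D. Ring C becomes a dihalide with iodine at C5 and bromine at C1, the bromine being kept for the final coupling. The forward coupling must react at C–I and leave C–Br.

**29 to 28 to 27.** An O–methyl and a C–I bond are removed. In the forward direction the free hydroxyl of 27 directs iodine to its only free ortho position.

**26 to 24 to 22 and 23.** The ring D hydroxyl is traced to a formyl group, then the D–O–E bond is cut between the ring E oxygen and the ring D carbon. The formyl group of 22 first activates the doubly flanked neighbouring bromide for coupling and then becomes the oxygen that binds ring C.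

## Other disconnections considered

**Alternative 1:** The cut is at ring D: the C–O bond of the C–O–D ether and a C–I bond at the carbon that will later carry the ring E oxygen. In the forward step fluoride converts the ortho-silyl aryl triflate A2 into aryne A3, and the phenoxide of A4 attacks the aryne carbon remote from the flanking methoxy group. The carbanionic centre created next to that methoxy is then capped by iodine transfer from a perfluoroalkyl iodide, giving A1.
- In favour: one metal-free operation sets both vicinal bonds on the most heavily substituted ring, with regiochemistry dictated by the methoxy-induced aryne distortion. The chosen plan needs three steps (11, 12, 15) for the same two bonds, so at ring D the aryne route is the better on step economy.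
- Against: the iodine of A1 sits between an aryloxy and a methoxy group with no activating neighbour, so turning it into the D–O–E ether is harder than step 11, where an ortho formyl group helps. Protonation of the carbanionic centre would compete with iodination, and A2 needs several steps. The benzyloxy group on ring C of A1 unmasks a phenol, which would force the B–O–C ether to be made with ring B as the electrophile at its most crowded carbon.
- Comparison: both plans avoid metal catalysis at one congested bond and are equal in regiocontrol. The aryne route leaves the A–O–B ether, the most hindered one, unsolved. A three-component ionic process also has more escape paths than a unimolecular pericyclic one.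

**Alternative 2:** The cut is a C–C bond of ring A, between the ether-bearing carbon and a neighbouring hydroxylated carbon. In the forward step methoxide opens dioxinone A6 to the triketide ester A7; its C6 carbanion acylates the C1 ester carbon, and enolisation gives A5.
- In favour: it shares the central idea of the chosen plan, since the A–O–B ether is never forged at an aromatic carbon of ring A but enters as an alkyl aryl ether. It avoids trichloroethylene and organolithiums, so on safety it is the better. Ring A emerges with free hydroxyls, which leaves three fewer methyl ethers for the final step.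
- Against: C6 is the least acidic site of A7, because C2 and C4 are doubly activated. O-acylation to a 4-hydroxypyranone and aldol-type closures are open, so the mode of folding is not enforced by the substrate. A5 is an air-sensitive, C-nucleophilic phloroglucinol that would need re-protection before any copper coupling, or the ring A construction would have to be placed last on a large molecule.
- Comparison: equal in structural logic, weaker in mechanistic control. Step count would be similar or lower only if the folding were selective.

**Alternative 3:** The cut removes two C–C bonds of ring E, which is assembled from the alkyne carbons of the ring D ynol ether A9 and the four carbons of cyclobutenone A10. In the forward step heating A9 with A10 gives A8 through a cascade of four pericyclic events.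
- In favour: it belongs to the same reaction family as the chosen key step and forms, without metal, an ether whose ring D carbon is flanked by two oxygens. Regiochemistry follows from the polarisation of the ynol ether. It needs the same trichloroethylene chemistry as the chosen plan, so the two are equal on hazards.
- Against: ring E is the simplest ring of the target. It is available as phenol 23, and its ether is made in one copper step in the chosen plan. A10 is not a stock compound, and the bimolecular cycloaddition competes with ketene self-reaction. The differentiated ethoxy, methoxy and hydroxy groups that result are not needed here.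
- Comparison: the mechanism is as well controlled as in the chosen plan, but it is spent on the least demanding ether, and the step count would be higher. The chosen plan applies the same logic to the A–O–B ether, where no good alternative exists.

Key step: step 8

Remarks on the chemistry:
- Racemic 2, 15 and 16 are drawn as one enantiomer. Their stereocentre is lost in steps 1 and 8, and the target is achiral.
- 16 and 19 are isomers (C23H24O7), so the key step is balanced as drawn.
- 22, 23 and 27 are taken as purchased.
- Safety choices: aqueous H2O2 instead of a peracid, K2CO3 instead of a metal hydride with trichloroethylene (dichloroacetylene is never isolated), a tin-free main line, and BBr3 only in the last step. 1 is a strong skin sensitiser.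

Step 1
Reactants: 1 dimethyl squarate (3,4-dimethoxycyclobut-3-ene-1,2-dione)
Product: 3 3-methoxycyclobut-3-ene-1,2-dione, via hydroxycyclobutenone 2 (not isolated)
Conditions: LiAlH(OtBu)3, THF, −78 → −20 °C; 1 M HCl quench; then 12 M HCl (cat.), CH2Cl2, rt
Reagents that add atoms: none
Why: Hindered-hydride 1,2-reduction of a squarate ester stops at the hydroxy enone 2; acid then ionises the allylic hydroxyl and expels methanol to give the semisquarate (known semisquarate synthesis), and the stereocentre of 2 is lost.

Step 2
Reactants: 4 2,4,6-trimethoxybenzaldehyde
Product: 6 2,4,6-trimethoxyphenol, via aryl formate 5 (not isolated)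
Conditions: 30% H2O2, H2SO4 (cat.), MeOH, 0 °C → rt, argon
Reagents that add atoms: hydrogen peroxide, OO
Why: Acid-catalysed Dakin oxidation: the electron-rich aryl group migrates to oxygen (Baeyer–Villiger type) and the formate is methanolysed in the same pot; 6 is used fresh because it is air-sensitive.

Step 3
Reactants: 6 2,4,6-trimethoxyphenol; 7 trichloroethylene
Product: 9 2-{[(E)-1,2-dichloroethenyl]oxy}-1,3,5-trimethoxybenzene, via dichloroacetylene 8 (not isolated)
Conditions: K2CO3, DMF, 70 °C, argon
Reagents that add atoms: none
Why: The base eliminates HCl from 7 and the phenoxide adds anti to the transient dichloroacetylene, giving the E-dichlorovinyl ether (standard entry to ynol ethers); the crowded ether oxygen is attached to a non-aromatic carbon without any coupling.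

Step 4
Reactants: 9 2-{[(E)-1,2-dichloroethenyl]oxy}-1,3,5-trimethoxybenzene
Product: 12 2-(ethynyloxy)-1,3,5-trimethoxybenzene, via chloroalkynyl ether 10 (not isolated), via lithium acetylide 11 (not isolated)
Conditions: n-BuLi (2.2 equiv), THF, −78 → −40 °C; then MeOH, −78 °C
Reagents that add atoms: none
Why: Elimination of HCl gives the chloroalkyne and chlorine–lithium exchange the acetylide, which is protonated to the terminal ynol ether (dichlorovinyl ether route to alkynyl ethers); the low temperature keeps the ring A positions between two methoxy groups from being lithiated.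

Step 5
Reactants: 12 2-(ethynyloxy)-1,3,5-trimethoxybenzene
Product: 13 2-[(1-bromoethenyl)oxy]-1,3,5-trimethoxybenzene
Conditions: TMSBr (1.0 equiv), MeOH (1.0 equiv), CH2Cl2, −40 °C; concentrated cold under argon and used crude
Reagents that add atoms: bromotrimethylsilane, C[Si](C)(C)Br
Why: Markovnikov hydrobromination of an ynol ether: protonation at the terminal carbon gives an oxygen-stabilised cation that bromide captures at the oxygen-bearing carbon; one equivalent of anhydrous HBr made in the flask limits double addition.

Step 6
Reactants: 13 2-[(1-bromoethenyl)oxy]-1,3,5-trimethoxybenzene; 3 3-methoxycyclobut-3-ene-1,2-dione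
Product: 15 racemic 4-hydroxy-3-methoxy-4-[1-(2,4,6-trimethoxyphenoxy)ethenyl]cyclobut-2-en-1-one, via vinyllithium 14 (not isolated)
Conditions: t-BuLi (2.0 equiv), THF, −78 °C; cannulated into 3, THF, −78 °C; NH4Cl (aq), −78 °C
Reagents that add atoms: none
Why: Bromine–lithium exchange gives the 1-aryloxyvinyllithium, which adds 1,2 to the ketone-like carbonyl beside the methoxy-bearing carbon and not to the vinylogous ester carbonyl (established regiochemistry for organolithium addition to 3-alkoxycyclobutenediones). The quaternary centre forms as a racemate and is erased in step 8.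

Step 7
Reactants: 15 racemic 4-hydroxy-3-methoxy-4-[1-(2,4,6-trimethoxyphenoxy)ethenyl]cyclobut-2-en-1-one
Product: 16 racemic 4-(benzyloxy)-3-methoxy-4-[1-(2,4,6-trimethoxyphenoxy)ethenyl]cyclobut-2-en-1-one
Conditions: BnBr, Ag2O, MeCN, rt, dark
Reagents that add atoms: benzyl bromide, BrCc1ccccc1
Why: Ag2O-promoted O-alkylation (Purdie type) of the tertiary ketol works without a free alkoxide, which would trigger ring opening, and without acid, which would cleave the enol ether; the same conditions are used for methyl and allyl ethers of such carbinols.

Step 8
Reactants: 16 racemic 4-(benzyloxy)-3-methoxy-4-[1-(2,4,6-trimethoxyphenoxy)ethenyl]cyclobut-2-en-1-one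
Product: 19 4-(benzyloxy)-3-methoxy-5-(2,4,6-trimethoxyphenoxy)phenol, via dienylketene 17 (not isolated), via cyclohexadienone 18 (not isolated)
Conditions: PhMe (degassed, base-washed glass), 110 °C
Reagents that add atoms: none
Why: Heating cleaves the bond between the carbonyl carbon and the quaternary carbon by conrotatory four-electron electrocyclic opening and gives the (Z)-dienylketene 17. The benzyloxy group, a lone-pair donor, prefers outward rotation (torquoselectivity), which places the 1-aryloxyvinyl group inward, next to the ketene. Thermal disrotatory six-electron electrocyclisation then joins the ketene carbon to the vinyl CH2 carbon and closes the six-membered carbocycle as dienone 18, which enolises to phenol 19. The closest known reaction type is the thermal ring expansion of 4-alkenyl-4-alkoxy- or 4-hydroxycyclobutenones made from squarate esters and alkenyllithiums (Moore rearrangement); the aryloxyvinyl group is a new member of a known substrate class. No stereocentre is created, and the racemic centre of 16 is consumed. The step needs torquoselectivity and clean six-electron closure: the donor at C4 secures the first, and the unhindered terminal CH2 held cis to the ketene secures the second. The oxygen pattern was fixed in step 6, so the ring closure has no regiochemical choice left. Aromatisation makes the sequence irreversible.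

Step 9
Reactants: 19 4-(benzyloxy)-3-methoxy-5-(2,4,6-trimethoxyphenoxy)phenol
Product: 20 2-(benzyloxy)-1,5-dimethoxy-3-(2,4,6-trimethoxyphenoxy)benzene
Conditions: MeI, K2CO3, acetone, 50 °C
Reagents that add atoms: iodomethane, CI
Why: Williamson methylation of the only free, unhindered phenol.

Step 10
Reactants: 20 2-(benzyloxy)-1,5-dimethoxy-3-(2,4,6-trimethoxyphenoxy)benzene
Product: 21 2,4-dimethoxy-6-(2,4,6-trimethoxyphenoxy)phenol
Conditions: H2 (1 atm), 10% Pd/C, EtOAc–MeOH, rt
Reagents that add atoms: none
Why: Hydrogenolysis removes the benzyl ether and leaves methyl and diaryl ethers untouched, freeing the ring B oxygen that will bind ring C.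

Step 11
Reactants: 22 2-bromo-3,4,5-trimethoxybenzaldehyde; 23 3,4,5-trimethoxyphenol
Product: 24 3,4,5-trimethoxy-2-(3,4,5-trimethoxyphenoxy)benzaldehyde
Conditions: CuI (10 mol%), picolinic acid (20 mol%), K3PO4, DMSO, 90 °C
Reagents that add atoms: none
Why: Ullmann-type ether synthesis; the ortho formyl group activates the doubly flanked bromide, and the phenol partner is unhindered.

Step 12
Reactants: 24 3,4,5-trimethoxy-2-(3,4,5-trimethoxyphenoxy)benzaldehyde
Product: 26 3,4,5-trimethoxy-2-(3,4,5-trimethoxyphenoxy)phenol, via aryl formate 25 (not isolated)
Conditions: 30% H2O2, H2SO4 (cat.), MeOH, rt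
Reagents that add atoms: hydrogen peroxide, OO
Why: Acid-catalysed Dakin oxidation; the ortho aryloxy and para methoxy groups make the aryl ring the migrating group, and the formate is cleaved in the pot.

Step 13
Reactants: 27 4-bromo-2-methoxyphenol
Product: 28 4-bromo-2-iodo-6-methoxyphenol
Conditions: NIS, TsOH (cat.), MeCN, 0 °C → rt
Reagents that add atoms: N-iodosuccinimide, O=C1CCC(=O)N1I
Why: Electrophilic iodination; the hydroxyl directs to its only free ortho position because the para position is blocked by bromine.

Step 14
Reactants: 28 4-bromo-2-iodo-6-methoxyphenol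
Product: 29 5-bromo-1-iodo-2,3-dimethoxybenzene
Conditions: MeI, K2CO3, acetone, 50 °C
Reagents that add atoms: iodomethane, CI
Why: Williamson methylation of the phenol.

Step 15
Reactants: 26 3,4,5-trimethoxy-2-(3,4,5-trimethoxyphenoxy)phenol; 29 5-bromo-1-iodo-2,3-dimethoxybenzene
Product: 30 1-(5-bromo-2,3-dimethoxyphenoxy)-3,4,5-trimethoxy-2-(3,4,5-trimethoxyphenoxy)benzene
Conditions: 29 (2 equiv), CuI (10 mol%), picolinic acid (20 mol%), K3PO4, DMSO, 80 °C
Reagents that add atoms: none
Why: Ullmann-type etherification, chemoselective for the C–I bond over the C–Br bond at moderate temperature; an excess of 29 suppresses reaction at the bromide, which is kept for step 16.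

Step 16
Reactants: 21 2,4-dimethoxy-6-(2,4,6-trimethoxyphenoxy)phenol; 30 1-(5-bromo-2,3-dimethoxyphenoxy)-3,4,5-trimethoxy-2-(3,4,5-trimethoxyphenoxy)benzene
Product: 31 5-[2,4-dimethoxy-6-(2,4,6-trimethoxyphenoxy)phenoxy]-1,2-dimethoxy-3-[3,4,5-trimethoxy-2-(3,4,5-trimethoxyphenoxy)phenoxy]benzene
Conditions: CuI (20 mol%), picolinic acid (40 mol%), K3PO4, DMSO, 100 °C, argon
Reagents that add atoms: none
Why: Ligand-accelerated Ullmann etherification; the picolinic acid system is the one suited to doubly ortho-substituted phenols, and the bromide of 30 has two ortho hydrogens.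

Step 17
Reactants: 31 5-[2,4-dimethoxy-6-(2,4,6-trimethoxyphenoxy)phenoxy]-1,2-dimethoxy-3-[3,4,5-trimethoxy-2-(3,4,5-trimethoxyphenoxy)phenoxy]benzene
Product: 32 pseudopentafuhalol D
Conditions: BBr3 (excess, at least 1.5 equiv per OMe), CH2Cl2, −78 °C → rt; then H2O, 0 °C, argon
Reagents that add atoms: none
Why: Lewis-acid demethylation: each methyl ether is cleaved by bromide attack on the boron-complexed methyl group, while diaryl ethers lack an alkyl carbon to attack and survive; work-up is under inert gas to protect the pyrogallol units.

## Compound list

1 | dimethyl squarate (3,4-dimethoxycyclobut-3-ene-1,2-dione) | COC1=C(OC)C(=O)C1=O | starting material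
2 | racemic 4-hydroxy-2,3-dimethoxycyclobut-2-en-1-one (one enantiomer drawn) | COC1=C(OC)[C@@H](O)C1=O | intermediate
3 | 3-methoxycyclobut-3-ene-1,2-dione | COC1=CC(=O)C1=O | intermediate
4 | 2,4,6-trimethoxybenzaldehyde | COc1cc(OC)c(C=O)c(OC)c1 | starting material
5 | 2,4,6-trimethoxyphenyl formate | COc1cc(OC)c(OC=O)c(OC)c1 | intermediate
6 | 2,4,6-trimethoxyphenol | COc1cc(OC)c(O)c(OC)c1 | intermediate
7 | trichloroethylene | ClC=C(Cl)Cl | starting material
8 | dichloroacetylene | ClC#CCl | intermediate
9 | 2-{[(E)-1,2-dichloroethenyl]oxy}-1,3,5-trimethoxybenzene | Cl/C=C(/Cl)Oc1c(OC)cc(OC)cc1OC | intermediate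
10 | 2-[(chloroethynyl)oxy]-1,3,5-trimethoxybenzene | ClC#COc1c(OC)cc(OC)cc1OC | intermediate
11 | lithium 2-(2,4,6-trimethoxyphenoxy)ethynide | [Li]C#COc1c(OC)cc(OC)cc1OC | intermediate
12 | 2-(ethynyloxy)-1,3,5-trimethoxybenzene | C#COc1c(OC)cc(OC)cc1OC | intermediate
13 | 2-[(1-bromoethenyl)oxy]-1,3,5-trimethoxybenzene | C=C(Br)Oc1c(OC)cc(OC)cc1OC | intermediate
14 | [1-(2,4,6-trimethoxyphenoxy)ethenyl]lithium | [Li]C(=C)Oc1c(OC)cc(OC)cc1OC | intermediate
15 | racemic 4-hydroxy-3-methoxy-4-[1-(2,4,6-trimethoxyphenoxy)ethenyl]cyclobut-2-en-1-one (one enantiomer drawn) | COC1=CC(=O)[C@@]1(O)C(=C)Oc1c(OC)cc(OC)cc1OC | intermediate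
16 | racemic 4-(benzyloxy)-3-methoxy-4-[1-(2,4,6-trimethoxyphenoxy)ethenyl]cyclobut-2-en-1-one (one enantiomer drawn) | COC1=CC(=O)[C@@]1(OCc1ccccc1)C(=C)Oc1c(OC)cc(OC)cc1OC | intermediate
17 | (3Z)-4-(benzyloxy)-3-methoxy-5-(2,4,6-trimethoxyphenoxy)hexa-1,3,5-trien-1-one | O=C=C/C(OC)=C(\C(=C)Oc1c(OC)cc(OC)cc1OC)OCc1ccccc1 | intermediate
18 | 4-(benzyloxy)-3-methoxy-5-(2,4,6-trimethoxyphenoxy)cyclohexa-2,4-dien-1-one | O=C1C=C(OC)C(OCc2ccccc2)=C(Oc2c(OC)cc(OC)cc2OC)C1 | intermediate
19 | 4-(benzyloxy)-3-methoxy-5-(2,4,6-trimethoxyphenoxy)phenol | COc1cc(O)cc(Oc2c(OC)cc(OC)cc2OC)c1OCc1ccccc1 | intermediate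
20 | 2-(benzyloxy)-1,5-dimethoxy-3-(2,4,6-trimethoxyphenoxy)benzene | COc1cc(OC)cc(Oc2c(OC)cc(OC)cc2OC)c1OCc1ccccc1 | intermediate
21 | 2,4-dimethoxy-6-(2,4,6-trimethoxyphenoxy)phenol | COc1cc(OC)c(O)c(Oc2c(OC)cc(OC)cc2OC)c1 | intermediate
22 | 2-bromo-3,4,5-trimethoxybenzaldehyde | COc1cc(C=O)c(Br)c(OC)c1OC | starting material
23 | 3,4,5-trimethoxyphenol | COc1cc(O)cc(OC)c1OC | starting material
24 | 3,4,5-trimethoxy-2-(3,4,5-trimethoxyphenoxy)benzaldehyde | COc1cc(C=O)c(Oc2cc(OC)c(OC)c(OC)c2)c(OC)c1OC | intermediate
25 | 3,4,5-trimethoxy-2-(3,4,5-trimethoxyphenoxy)phenyl formate | COc1cc(OC=O)c(Oc2cc(OC)c(OC)c(OC)c2)c(OC)c1OC | intermediate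
26 | 3,4,5-trimethoxy-2-(3,4,5-trimethoxyphenoxy)phenol | COc1cc(O)c(Oc2cc(OC)c(OC)c(OC)c2)c(OC)c1OC | intermediate
27 | 4-bromo-2-methoxyphenol | COc1cc(Br)ccc1O | starting material
28 | 4-bromo-2-iodo-6-methoxyphenol | COc1cc(Br)cc(I)c1O | intermediate
29 | 5-bromo-1-iodo-2,3-dimethoxybenzene | COc1cc(Br)cc(I)c1OC | intermediate
30 | 1-(5-bromo-2,3-dimethoxyphenoxy)-3,4,5-trimethoxy-2-(3,4,5-trimethoxyphenoxy)benzene | COc1cc(Br)cc(Oc2cc(OC)c(OC)c(OC)c2Oc2cc(OC)c(OC)c(OC)c2)c1OC | intermediate
31 | 5-[2,4-dimethoxy-6-(2,4,6-trimethoxyphenoxy)phenoxy]-1,2-dimethoxy-3-[3,4,5-trimethoxy-2-(3,4,5-trimethoxyphenoxy)phenoxy]benzene | COc1cc(OC)c(Oc2cc(OC)cc(OC)c2Oc2cc(OC)c(OC)c(Oc3cc(OC)c(OC)c(OC)c3Oc3cc(OC)c(OC)c(OC)c3)c2)c(OC)c1 | intermediate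
32 | pseudopentafuhalol D, 5-[2,4-dihydroxy-6-(2,4,6-trihydroxyphenoxy)phenoxy]-3-[3,4,5-trihydroxy-2-(3,4,5-trihydroxyphenoxy)phenoxy]benzene-1,2-diol | Oc1cc(O)c(Oc2cc(O)cc(O)c2Oc2cc(O)c(O)c(Oc3cc(O)c(O)c(O)c3Oc3cc(O)c(O)c(O)c3)c2)c(O)c1 | target

## Step count and least certain steps

Total: 17 steps. Longest linear sequence: 11 steps (2, 3, 4, 5, 6, 7, 8, 9, 10, 16, 17, from 4). Side branches: step 1; steps 11, 12, 15; steps 13, 14.

**Step 8 (key step).** The open-chain ketene may be diverted before the six-electron closure. This could happen through inward rotation of the benzyloxy group, which gives a conformer that cannot close, through ketene self-reaction, or through acid-induced cleavage of the enol ether during heating. The fallback sets out from 15 and drops the benzyl ether. The free carbinol 15 should be heated in THF or benzene at 65–80 °C; this is the hydroxy variant of the same ring expansion, in which the hydroxyl has the strongest outward preference and the product tautomerises directly. It should give the hydroquinone 2-methoxy-6-(2,4,6-trimethoxyphenoxy)benzene-1,4-diol F1. Mono-methylation of F1 at its unhindered hydroxyl (MeI 1.0 equiv, K2CO3, acetone, rt, argon) then returns to the route at 21 without steps 7, 9 and 10; the other hydroxyl is shielded by two oxygen neighbours.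

**Step 6.** The vinyllithium 14 may be lost by expulsion of the aryloxide from the carbanionic carbon (carbenoid decomposition) before it adds. It may also deprotonate 3 or attack the wrong carbonyl. The fallback leaves the squarate line and makes the crowded ether by copper catalysis. It sets out from 6, which is coupled (CuI, picolinic acid, K3PO4, DMSO, 90 °C) with purchased 2-bromo-4,6-dimethoxybenzaldehyde F2. The bromide of F2 is activated by the ortho formyl group and has only one ortho substituent. The product 2,4-dimethoxy-6-(2,4,6-trimethoxyphenoxy)benzaldehyde F3 is then oxidised under the conditions of step 12, through 2,4-dimethoxy-6-(2,4,6-trimethoxyphenoxy)phenyl formate F4, and the route is rejoined at 21.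

**Step 5.** Hydrolysis of the 1-bromovinyl ether to the aryl acetate, or a second addition of HBr during concentration, may leave little 13 for step 6. The fallback sets out from 12 and uses a stable tin intermediate. Hydrostannation with Bu3SnH and Pd(PPh3)4 (THF, 0 °C), which places tin on the oxygen-bearing carbon of alkoxyalkynes, should give tributyl[1-(2,4,6-trimethoxyphenoxy)ethenyl]stannane F5, which can be chromatographed. Tin–lithium exchange with n-BuLi (THF, −78 °C) gives 14 and rejoins the route at 14 inside step 6. The cost is the handling of toxic organotin.

**Step 16.** Ether formation at the doubly ortho-flanked, electron-rich phenol 21 may be slow, so that oxidative degradation of 21 or loss of bromine from 30 takes over. The fallback changes the order of bond formation and sets out from 21. Purchased 2-bromo-6-methoxyphenol F6 is iodinated para to the hydroxyl (NIS, MeCN) to 2-bromo-4-iodo-6-methoxyphenol F7 and methylated (MeI, K2CO3) to 1-bromo-5-iodo-2,3-dimethoxybenzene F8. Excess F8 is coupled with 21 at its unhindered iodide (CuI, picolinic acid, K3PO4, DMSO, 80 °C) to give 1-bromo-2,3-dimethoxy-5-[2,4-dimethoxy-6-(2,4,6-trimethoxyphenoxy)phenoxy]benzene F9. A second copper-catalysed coupling of F9 with phenol 26 at 100 °C rejoins the route at 31.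

**Step 15.** Discrimination between the C–I and C–Br bonds of 29 may be insufficient, leading to double arylation. The fallback sets out from 29 and replaces halide selectivity in the coupling by an oxidative coupling at room temperature. Selective iodine–magnesium exchange (iPrMgCl·LiCl, THF, −20 °C), B(OMe)3 and acidic work-up give (5-bromo-2,3-dimethoxyphenyl)boronic acid F10. Chan–Lam coupling of F10 with 26 (Cu(OAc)2 20 mol%, pyridine, O2, 4 Å MS, CH2Cl2, rt) leaves the bromide untouched and rejoins the route at 30.

**Step 17.** Cleavage of the thirteen methyl ethers may stop short and give mixtures of partial ethers, and the liberated pyrogallol units may oxidise during work-up. The fallback sets out from 31 and changes the cleavage principle from Lewis-acid activation to SN2 attack by a soft nucleophile. Sodium dodecane-1-thiolate, made from 1-dodecanethiol and NaOH in NMP, is used at 130 °C under argon, followed by acidification with HCl; this arrives directly at 32 and makes no new isolated compound.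

## Further compounds

F1 | step 8 | 2-methoxy-6-(2,4,6-trimethoxyphenoxy)benzene-1,4-diol | COc1cc(O)cc(Oc2c(OC)cc(OC)cc2OC)c1O
F2 | step 6 | 2-bromo-4,6-dimethoxybenzaldehyde | COc1cc(Br)c(C=O)c(OC)c1
F3 | step 6 | 2,4-dimethoxy-6-(2,4,6-trimethoxyphenoxy)benzaldehyde | COc1cc(OC)c(C=O)c(Oc2c(OC)cc(OC)cc2OC)c1
F4 | step 6 | 2,4-dimethoxy-6-(2,4,6-trimethoxyphenoxy)phenyl formate | COc1cc(OC)c(OC=O)c(Oc2c(OC)cc(OC)cc2OC)c1
F5 | step 5 | tributyl[1-(2,4,6-trimethoxyphenoxy)ethenyl]stannane | CCCC[Sn](CCCC)(CCCC)C(=C)Oc1c(OC)cc(OC)cc1OC
F6 | step 16 | 2-bromo-6-methoxyphenol | COc1cccc(Br)c1O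
F7 | step 16 | 2-bromo-4-iodo-6-methoxyphenol | COc1cc(I)cc(Br)c1O
F8 | step 16 | 1-bromo-5-iodo-2,3-dimethoxybenzene | COc1cc(I)cc(Br)c1OC
F9 | step 16 | 1-bromo-2,3-dimethoxy-5-[2,4-dimethoxy-6-(2,4,6-trimethoxyphenoxy)phenoxy]benzene | COc1cc(Oc2c(OC)cc(OC)cc2Oc2c(OC)cc(OC)cc2OC)cc(Br)c1OC
F10 | step 15 | (5-bromo-2,3-dimethoxyphenyl)boronic acid | COc1cc(Br)cc(B(O)O)c1OC
F0 | step 17 | none | none
A1 | alternative 1 | 5-(benzyloxy)-1-(2-iodo-3,4,5-trimethoxyphenoxy)-2,3-dimethoxybenzene | COc1cc(OCc2ccccc2)cc(Oc2cc(OC)c(OC)c(OC)c2I)c1OC
A2 | alternative 1 | 3,4,5-trimethoxy-2-(trimethylsilyl)phenyl trifluoromethanesulfonate | COc1cc(OS(=O)(=O)C(F)(F)F)c([Si](C)(C)C)c(OC)c1OC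
A3 | alternative 1 | 3,4,5-trimethoxybenzyne | COC1=C(OC)C(OC)=CC#C1
A4 | alternative 1 | 5-(benzyloxy)-2,3-dimethoxyphenol | COc1cc(OCc2ccccc2)cc(O)c1OC
A5 | alternative 2 | 2-[2-(benzyloxy)-3,5-dimethoxyphenoxy]benzene-1,3,5-triol | Oc1cc(O)c(Oc2cc(OC)cc(OC)c2OCc2ccccc2)c(O)c1
A6 | alternative 2 | 6-{3-[2-(benzyloxy)-3,5-dimethoxyphenoxy]-2-oxopropyl}-2,2-dimethyl-4H-1,3-dioxin-4-one | CC1(C)OC(=O)C=C(CC(=O)COc2cc(OC)cc(OC)c2OCc2ccccc2)O1
A7 | alternative 2 | methyl 6-[2-(benzyloxy)-3,5-dimethoxyphenoxy]-3,5-dioxohexanoate | COC(=O)CC(=O)CC(=O)COc1cc(OC)cc(OC)c1OCc1ccccc1
A8 | alternative 3 | 5-[6-(benzyloxy)-2,3,4-trimethoxyphenoxy]-3-ethoxy-2-methoxyphenol | CCOc1cc(Oc2c(OCc3ccccc3)cc(OC)c(OC)c2OC)cc(O)c1OC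
A9 | alternative 3 | 1-(benzyloxy)-2-(ethynyloxy)-3,4,5-trimethoxybenzene | C#COc1c(OCc2ccccc2)cc(OC)c(OC)c1OC
A10 | alternative 3 | racemic 3-ethoxy-4-methoxycyclobut-2-en-1-one (one enantiomer drawn) | CCOC1=CC(=O)[C@@H]1OC
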